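**Retrosynthetic overview**

1. Maltepolide D comes from desilylation and C5 oxidation of a 20-membered macrocycle. Its 6E,8Z-diene arises from a ring-closing Sonogashira coupling (C7–C8) followed by Z-selective semi-reduction.
2. Key disconnection: the C1–O19 ester C–O bond, formed by zerovalent-palladium-catalysed syn-1,4 (SN2′) addition of acid fragment A (C1–C7) to the vinyl epoxide of fragment B (C8–C24). This sets C19 and the 20E-alkene and frees 22-OH.
3. Fragment B comes from cross-metathesis of the oxolane core with vinyl epoxide fragment C (C20–C24), Still–Gennari olefination (12Z) and catalytic asymmetric propargylation (C11).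
4. The oxolane core comes from 5-exo epoxide opening (O17 to C14, inversion) after anti-crotylation, with chirality from a Sharpless kinetic resolution. Fragment A comes from anti-crotylation and methacrylate ring-closing metathesis (the δ-lactone fixes 2Z and C4). Fragment C comes from (S)-but-3-yn-2-ol.
5. Ring order: oxolane ring first (step 5), 20-membered macrolactone ring last (step 24). The oxiranes and the δ-lactone are temporary rings.

Assumption: positions are named with maltepolide numbering (C1 = lactone carbonyl, C19 = lactone carbinol, C24 = side-chain methyl); the (−)-(E)-crotyl-B(Ipc)2 solution (Ipc from (+)-α-pinene) is prepared by the standard procedure and not counted as a step.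

**Oxolane core and northern chain**

Step 1
Reactants: 1 (±)-hexa-1,5-dien-3-ol
Product: 2 (1S)-1-[(2R)-oxiran-2-yl]but-3-en-1-ol
Conditions: Ti(OiPr)4 (10 mol%), L-(+)-DIPT (15 mol%), t-BuOOH (0.5 equiv), 4 Å MS, CH2Cl2, −20 °C
Reagents that add atoms: tert-butyl hydroperoxide, CC(C)(C)OO
Why: Sharpless asymmetric epoxidation run as a kinetic resolution: with L-(+)-tartrate the (S)-alcohol reacts fast and is epoxidised only at its allylic vinyl group to the erythro epoxy alcohol, which fixes C15 and the pre-inversion centre C14, while the (R)-alcohol stays behind.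

Step 2
Reactants: 2 (1S)-1-[(2R)-oxiran-2-yl]but-3-en-1-ol
Product: 3 (2R)-2-[(1S)-1-methoxybut-3-en-1-yl]oxirane
Conditions: NaH, MeI, THF, 0 °C
Reagents that add atoms: iodomethane, CI
Why: Williamson O-methylation of the sodium alkoxide installs the C15 methoxy group without touching either stereocentre.

Step 3
Reactants: 3 (2R)-2-[(1S)-1-methoxybut-3-en-1-yl]oxirane
Product: 5 (3S)-3-methoxy-3-[(2R)-oxiran-2-yl]propanal, via ozonide 4 (not isolated)
Conditions: O3, CH2Cl2, −78 °C; then PPh3, −78 °C to rt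
Reagents that add atoms: ozone, [O-][O+]=O
Why: Ozonolysis with reductive work-up cleaves the only alkene to the C17 aldehyde, which is used crude to avoid β-elimination of methanol.

Step 4
Reactants: 5 (3S)-3-methoxy-3-[(2R)-oxiran-2-yl]propanal
Product: 7 (3S,4R,6S)-6-methoxy-3-methyl-6-[(2R)-oxiran-2-yl]hex-1-en-4-ol, via borinate 6 (not isolated)
Conditions: (−)-(E)-crotyl-B(Ipc)2, THF/Et2O, −78 °C; then NaBO3·4H2O, THF/H2O, rt
Reagents that add atoms: (−)-(E)-crotyldiisopinocampheylborane, C/C=C/CB([C@@H]1C[C@@H]2C[C@H]([C@H]1C)C2(C)C)[C@@H]1C[C@@H]2C[C@H]([C@H]1C)C2(C)C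
Why: Brown crotylboration: the (E)-crotylborane reacts through a closed chair transition state to give the anti adduct, and the isopinocampheyl groups override the remote methoxy centre to set the C17 carbinol and C18 methyl centres.

Step 5
Reactants: 7 (3S,4R,6S)-6-methoxy-3-methyl-6-[(2R)-oxiran-2-yl]hex-1-en-4-ol
Product: 8 [(2S,3S,5R)-5-[(2S)-but-3-en-2-yl]-3-methoxyoxolan-2-yl]methanol
Conditions: CSA (10 mol%), CH2Cl2, 0 °C to rt
Reagents that add atoms: none
Why: Acid-catalysed 5-exo-tet epoxide opening (intramolecular etherification) by the C17 hydroxyl inverts C14 and closes the 2,5-trans-oxolane with the C14 substituent cis to the methoxy group.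

Step 6
Reactants: 8 [(2S,3S,5R)-5-[(2S)-but-3-en-2-yl]-3-methoxyoxolan-2-yl]methanol
Product: 9 (2R,3S,5R)-5-[(2S)-but-3-en-2-yl]-3-methoxyoxolane-2-carbaldehyde
Conditions: Dess–Martin periodinane, CH2Cl2, 0 °C to rt
Reagents that add atoms: none
Why: Dess–Martin oxidation of the primary alcohol under near-neutral conditions keeps the α-alkoxy centre C14 intact.

Step 7
Reactants: 9 (2R,3S,5R)-5-[(2S)-but-3-en-2-yl]-3-methoxyoxolane-2-carbaldehyde
Product: 10 ethyl (2Z)-3-[(2S,3S,5R)-5-[(2S)-but-3-en-2-yl]-3-methoxyoxolan-2-yl]-2-methylprop-2-enoate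
Conditions: (CF3CH2O)2P(O)CH(Me)CO2Et, KN(SiMe3)2, 18-crown-6, THF, −78 °C
Reagents that add atoms: ethyl 2-[bis(2,2,2-trifluoroethoxy)phosphoryl]propanoate, CCOC(=O)C(C)P(=O)(OCC(F)(F)F)OCC(F)(F)F
Why: Still–Gennari olefination: the electron-poor phosphonate eliminates fast from the kinetic adduct and gives the (Z)-α-methyl enoate, which becomes the 12Z-alkene.

Step 8
Reactants: 10 ethyl (2Z)-3-[(2S,3S,5R)-5-[(2S)-but-3-en-2-yl]-3-methoxyoxolan-2-yl]-2-methylprop-2-enoate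
Product: 11 (2Z)-3-[(2S,3S,5R)-5-[(2S)-but-3-en-2-yl]-3-methoxyoxolan-2-yl]-2-methylprop-2-en-1-ol
Conditions: iBu2AlH, CH2Cl2, −78 °C
Reagents that add atoms: none
Why: Hydride reduction of the ester with iBu2AlH gives the (Z)-allylic alcohol without touching either alkene.

**Fragment C (vinyl epoxide)**

Step 9
Reactants: 12 (2S)-but-3-yn-2-ol; 13 bromoethene
Product: 14 (2S)-hex-5-en-3-yn-2-ol
Conditions: Pd(PPh3)2Cl2 (2 mol%), CuI (4 mol%), iPr2NH, THF, 0 °C to rt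
Reagents that add atoms: none
Why: Sonogashira coupling joins the terminal alkyne to vinyl bromide and leaves the carbinol centre (C23) untouched.

Step 10
Reactants: 14 (2S)-hex-5-en-3-yn-2-ol
Product: 15 (2S,3E)-hexa-3,5-dien-2-ol
Conditions: NaAlH2(OCH2CH2OMe)2, THF, 0 °C to rt
Reagents that add atoms: none
Why: Alkoxide-directed trans-hydroalumination of the propargylic alcohol (Red-Al reduction) gives the (E)-alkene.

Step 11
Reactants: 15 (2S,3E)-hexa-3,5-dien-2-ol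
Product: 16 (1S)-1-[(2S,3S)-3-ethenyloxiran-2-yl]ethan-1-ol
Conditions: Ti(OiPr)4 (10 mol%), L-(+)-DIPT (15 mol%), t-BuOOH, 4 Å MS, CH2Cl2, −20 °C
Reagents that add atoms: tert-butyl hydroperoxide, CC(C)(C)OO
Why: Sharpless asymmetric epoxidation in the matched case: L-(+)-tartrate epoxidises only the allylic double bond of the (S)-alcohol to the erythro trans-epoxide, setting C21 and C22.

Step 12
Reactants: 16 (1S)-1-[(2S,3S)-3-ethenyloxiran-2-yl]ethan-1-ol
Product: 17 tert-butyl{(1S)-1-[(2R,3S)-3-ethenyloxiran-2-yl]ethoxy}dimethylsilane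
Conditions: TBSCl, imidazole, DMF, 0 °C to rt
Reagents that add atoms: tert-butylchlorodimethylsilane, CC(C)(C)[Si](C)(C)Cl
Why: Standard silylation protects the C23 hydroxyl and later shields the neighbouring allyl terminus.

**Completion of fragment B**

Step 13
Reactants: 11 (2Z)-3-[(2S,3S,5R)-5-[(2S)-but-3-en-2-yl]-3-methoxyoxolan-2-yl]-2-methylprop-2-en-1-ol; 17 tert-butyl{(1S)-1-[(2R,3S)-3-ethenyloxiran-2-yl]ethoxy}dimethylsilane
Product: 18 (2Z)-3-[(2S,3S,5R)-5-[(2S,3E)-4-[(2S,3R)-3-[(1S)-1-(tert-butyldimethylsilyloxy)ethyl]oxiran-2-yl]but-3-en-2-yl]-3-methoxyoxolan-2-yl]-2-methylprop-2-en-1-ol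
Conditions: 17 (3 equiv), second-generation Hoveyda–Grubbs catalyst RuCl2(H2IMes)(=CH-C6H4-2-OiPr) (10 mol%), CH2Cl2, 40 °C
Reagents that add atoms: none
Why: Olefin cross-metathesis joins the only terminal alkene of 11 to the vinyl epoxide; the trisubstituted Z-alkene is inert and the E-alkene is favoured.

Step 14
Reactants: 18 (2Z)-3-[(2S,3S,5R)-5-[(2S,3E)-4-[(2S,3R)-3-[(1S)-1-(tert-butyldimethylsilyloxy)ethyl]oxiran-2-yl]but-3-en-2-yl]-3-methoxyoxolan-2-yl]-2-methylprop-2-en-1-ol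
Product: 19 (2Z)-3-[(2S,3S,5R)-5-[(2S,3E)-4-[(2S,3R)-3-[(1S)-1-(tert-butyldimethylsilyloxy)ethyl]oxiran-2-yl]but-3-en-2-yl]-3-methoxyoxolan-2-yl]-2-methylprop-2-enal
Conditions: MnO2, CH2Cl2, rt
Reagents that add atoms: none
Why: MnO2 oxidises the allylic alcohol to the (Z)-enal under neutral conditions, so neither Z/E isomerisation nor epoxide opening occurs.

Step 15
Reactants: 19 (2Z)-3-[(2S,3S,5R)-5-[(2S,3E)-4-[(2S,3R)-3-[(1S)-1-(tert-butyldimethylsilyloxy)ethyl]oxiran-2-yl]but-3-en-2-yl]-3-methoxyoxolan-2-yl]-2-methylprop-2-enal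
Product: 20 (4R,5Z)-6-[(2S,3S,5R)-5-[(2S,3E)-4-[(2S,3R)-3-[(1S)-1-(tert-butyldimethylsilyloxy)ethyl]oxiran-2-yl]but-3-en-2-yl]-3-methoxyoxolan-2-yl]-5-methylhex-5-en-1-yn-4-ol
Conditions: allenyl-B(pin), (R)-TRIP [(R)-3,3′-bis(2,4,6-triisopropylphenyl)-BINOL hydrogen phosphate] (10 mol%), 4 Å MS, toluene, −20 °C
Reagents that add atoms: allenylboronic acid pinacol ester, C=C=CB1OC(C)(C)C(C)(C)O1
Why: Chiral phosphoric acid-catalysed propargylation: the allenylboronate adds through a six-membered transition state held by the (R)-catalyst on the re face of the enal, which sets 11R and delivers the terminal alkyne (C8–C10).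

**Fragment A (acid)**

Step 16
Reactants: 21 prop-2-yn-1-ol
Product: 23 (2E)-3-iodo-2-methylprop-2-en-1-ol, via alkenylalane 22 (not isolated)
Conditions: AlMe3, Cp2ZrCl2 (25 mol%), CH2Cl2, 0 °C to rt; then I2, THF, −30 °C
Reagents that add atoms: trimethylaluminium, C[Al](C)C; iodine, [I][I]
Why: Negishi zirconium-catalysed syn-carboalumination puts methyl on C2 and aluminium on C3, and iodinolysis with retention gives the (E)-alkenyl iodide.

Step 17
Reactants: 23 (2E)-3-iodo-2-methylprop-2-en-1-ol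
Product: 24 (2E)-3-iodo-2-methylprop-2-enal
Conditions: MnO2, CH2Cl2, rt
Reagents that add atoms: none
Why: Neutral allylic oxidation with MnO2 gives the enal without loss of alkene geometry.

Step 18
Reactants: 24 (2E)-3-iodo-2-methylprop-2-enal
Product: 26 (1E,3S,4S)-1-iodo-2,4-dimethylhexa-1,5-dien-3-ol, via borinate 25 (not isolated)
Conditions: (−)-(E)-crotyl-B(Ipc)2, THF/Et2O, −78 °C; then NaBO3·4H2O, THF/H2O, rt
Reagents that add atoms: (−)-(E)-crotyldiisopinocampheylborane, C/C=C/CB([C@@H]1C[C@@H]2C[C@H]([C@H]1C)C2(C)C)[C@@H]1C[C@@H]2C[C@H]([C@H]1C)C2(C)C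
Why: Brown crotylboration through a chair transition state gives the anti adduct with reagent-controlled facial selectivity; its methyl-bearing carbon is the target's 4S centre and the carbinol is oxidised later.

Step 19
Reactants: 26 (1E,3S,4S)-1-iodo-2,4-dimethylhexa-1,5-dien-3-ol
Product: 27 (1E,3S,4S)-1-iodo-2,4-dimethylhexa-1,5-dien-3-yl 2-methylprop-2-enoate
Conditions: methacryloyl chloride, Et3N, DMAP (cat.), CH2Cl2, 0 °C
Reagents that add atoms: methacryloyl chloride, CC(=C)C(Cl)=O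
Why: Acylation of the secondary alcohol installs C1, C2 and the 2-methyl group as a metathesis partner.

Step 20
Reactants: 27 (1E,3S,4S)-1-iodo-2,4-dimethylhexa-1,5-dien-3-yl 2-methylprop-2-enoate
Product: 28 (5S,6S)-6-[(1E)-1-iodoprop-1-en-2-yl]-3,5-dimethyl-5,6-dihydro-2H-pyran-2-one
Conditions: second-generation Grubbs catalyst RuCl2(H2IMes)(PCy3)(=CHPh) (5 mol%), toluene, 80 °C
Reagents that add atoms: none
Why: Ring-closing metathesis of the methacrylate with the vinyl group gives the unsaturated δ-lactone; the six-membered ring enforces the 2Z geometry and the hindered alkenyl iodide does not take part.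

Step 21
Reactants: 28 (5S,6S)-6-[(1E)-1-iodoprop-1-en-2-yl]-3,5-dimethyl-5,6-dihydro-2H-pyran-2-one
Product: 31 (2Z,4S,5S,6E)-7-iodo-2,4,6-trimethyl-5-(triethylsilyloxy)hepta-2,6-dienoic acid, via lithium carboxylate 29 (not isolated), via bis-silyl ester 30 (not isolated)
Conditions: LiOH, THF/H2O, rt; concentrate; then TESCl, imidazole, DMF, rt; then K2CO3, MeOH/H2O, 0 °C, pH 5 work-up
Reagents that add atoms: lithium hydroxide, [Li+].[OH-]; chlorotriethylsilane, CC[Si](Cl)(CC)CC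
Why: Saponification opens the lactone, silylation caps both oxygens and the labile silyl ester alone is hydrolysed; the carboxylate is never acidified while 5-OH is free, so relactonisation is avoided.

**Union and endgame**

Step 22
Reactants: 20 (4R,5Z)-6-[(2S,3S,5R)-5-[(2S,3E)-4-[(2S,3R)-3-[(1S)-1-(tert-butyldimethylsilyloxy)ethyl]oxiran-2-yl]but-3-en-2-yl]-3-methoxyoxolan-2-yl]-5-methylhex-5-en-1-yn-4-ol; 31 (2Z,4S,5S,6E)-7-iodo-2,4,6-trimethyl-5-(triethylsilyloxy)hepta-2,6-dienoic acid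
Product: 32 seco ester (C1–O19 ester of acid 31 on the 19R carbinol; 20E; free 11-OH; free 22-OH; 23-OTBS; C8≡C9 alkyne; C7 iodide)
Conditions: Pd2(dba)3·CHCl3 (2.5 mol%), P(OPh)3 (20 mol%), 31 (1.2 equiv), THF, 0 °C, no base
Reagents that add atoms: none
Why: Proposed new method: zerovalent palladium carrying the π-acidic ligand P(OPh)3 ionises the strained vinyl epoxide with inversion to a syn,syn-π-allyl complex whose C22 alkoxide is protonated by acid 31, and the carboxylate then attacks, again with inversion, the allyl terminus remote from the electron-withdrawing and bulky C22/C23 oxygens, so the ester C–O bond forms at C19 on the face the epoxide oxygen left (21S gives 19R, 20E) while the electron-poor catalyst at 0 °C is expected to leave the alkenyl C–I bond and the terminal alkyne alone; the closest known reaction type is the zerovalent-palladium-catalysed cis-1,4-addition of simple carboxylic acids to cyclic diene monoepoxides together with Tsuji–Trost 1,4-chirality transfer of soft carbon nucleophiles, not yet shown for a complex (Z)-enoic acid on an acyclic trans-disubstituted vinyl epoxide beside an alkenyl iodide.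

Step 23
Reactants: 32 seco ester (C1–O19 ester of acid 31 on the 19R carbinol; 20E; free 11-OH; free 22-OH; 23-OTBS; C8≡C9 alkyne; C7 iodide)
Product: 33 bis-silylated seco ester (as 32 but 11-OTBS; 22-OTBS)
Conditions: TBSOTf, 2,6-lutidine, CH2Cl2, −78 °C
Reagents that add atoms: tert-butyldimethylsilyl triflate, CC(C)(C)[Si](C)(C)OS(=O)(=O)C(F)(F)F
Why: Silylation of the two free secondary alcohols protects them against the later C5 oxidation.

Step 24
Reactants: 33 bis-silylated seco ester (as 32 but 11-OTBS; 22-OTBS)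
Product: 34 (5S)-5-deoxo-5-(triethylsilyloxy)-8,9-didehydro-11,22,23-tris-O-(tert-butyldimethylsilyl)maltepolide D
Conditions: Pd(PPh3)4 (20 mol%), CuI (40 mol%), iPr2NH, THF (1 mM, degassed), rt
Reagents that add atoms: none
Why: Intramolecular Sonogashira coupling at high dilution closes the 20-membered ring, the alkenyl iodide reacting with retention (6E) faster than the hindered allylic ester can ionise.

Step 25
Reactants: 34 (5S)-5-deoxo-5-(triethylsilyloxy)-8,9-didehydro-11,22,23-tris-O-(tert-butyldimethylsilyl)maltepolide D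
Product: 35 (5S)-5-deoxo-5-(triethylsilyloxy)-11,22,23-tris-O-(tert-butyldimethylsilyl)maltepolide D
Conditions: Zn dust activated with Cu(OAc)2 and AgNO3, MeOH/H2O (1:1), 45 °C
Reagents that add atoms: none
Why: Boland reduction: activated zinc reduces only the conjugated alkyne by syn delivery of two hydrogens, giving the 8Z-alkene of the 6E,8Z-diene.

Step 26
Reactants: 35 (5S)-5-deoxo-5-(triethylsilyloxy)-11,22,23-tris-O-(tert-butyldimethylsilyl)maltepolide D
Product: 36 (5S)-5-deoxo-5-hydroxy-11,22,23-tris-O-(tert-butyldimethylsilyl)maltepolide D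
Conditions: HF·pyridine, pyridine, THF, 0 °C
Reagents that add atoms: none
Why: Buffered HF·pyridine cleaves the triethylsilyl ether much faster than the three secondary TBS ethers; the alcohol is oxidised at once to forestall translactonisation onto C1.

Step 27
Reactants: 36 (5S)-5-deoxo-5-hydroxy-11,22,23-tris-O-(tert-butyldimethylsilyl)maltepolide D
Product: 37 11,22,23-tris-O-(tert-butyldimethylsilyl)maltepolide D
Conditions: Dess–Martin periodinane, CH2Cl2, 0 °C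
Reagents that add atoms: none
Why: Dess–Martin oxidation of the dienylic alcohol gives the C5 ketone under non-basic conditions, so the now acidic C4 centre is not epimerised.

Step 28
Reactants: 37 11,22,23-tris-O-(tert-butyldimethylsilyl)maltepolide D
Product: 38 maltepolide D
Conditions: HF·pyridine, pyridine, THF, 0 °C to rt
Reagents that add atoms: none
Why: Fluoride-mediated global desilylation under mildly acidic conditions frees the 11-, 22- and 23-hydroxyls without base that could epimerise C4 or move the β,γ-alkene.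

**Compound list**

1 | (±)-hexa-1,5-dien-3-ol | C=CCC(O)C=C | starting material
2 | (1S)-1-[(2R)-oxiran-2-yl]but-3-en-1-ol | C=CC[C@H](O)[C@H]1CO1 | intermediate
3 | (2R)-2-[(1S)-1-methoxybut-3-en-1-yl]oxirane | C=CC[C@H](OC)[C@H]1CO1 | intermediate
4 | 3-[(2S)-2-methoxy-2-[(2R)-oxiran-2-yl]ethyl]-1,2,4-trioxolane (ozonide; trioxolane carbon unassigned) | C1OOC(O1)C[C@H](OC)[C@H]1CO1 | intermediate
5 | (3S)-3-methoxy-3-[(2R)-oxiran-2-yl]propanal | O=CC[C@H](OC)[C@H]1CO1 | intermediate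
6 | O-[bis(isopinocampheyl)boryl] ether (borinate) of 7 | C=C[C@H](C)[C@H](OB([C@@H]1C[C@@H]2C[C@H]([C@H]1C)C2(C)C)[C@@H]1C[C@@H]2C[C@H]([C@H]1C)C2(C)C)C[C@H](OC)[C@H]1CO1 | intermediate
7 | (3S,4R,6S)-6-methoxy-3-methyl-6-[(2R)-oxiran-2-yl]hex-1-en-4-ol | C=C[C@H](C)[C@H](O)C[C@H](OC)[C@H]1CO1 | intermediate
8 | [(2S,3S,5R)-5-[(2S)-but-3-en-2-yl]-3-methoxyoxolan-2-yl]methanol | OC[C@@H]1O[C@H](C[C@@H]1OC)[C@@H](C)C=C | intermediate
9 | (2R,3S,5R)-5-[(2S)-but-3-en-2-yl]-3-methoxyoxolane-2-carbaldehyde | O=C[C@@H]1O[C@H](C[C@@H]1OC)[C@@H](C)C=C | intermediate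
10 | ethyl (2Z)-3-[(2S,3S,5R)-5-[(2S)-but-3-en-2-yl]-3-methoxyoxolan-2-yl]-2-methylprop-2-enoate | CCOC(=O)/C(C)=C\[C@@H]1O[C@H](C[C@@H]1OC)[C@@H](C)C=C | intermediate
11 | (2Z)-3-[(2S,3S,5R)-5-[(2S)-but-3-en-2-yl]-3-methoxyoxolan-2-yl]-2-methylprop-2-en-1-ol | OC/C(C)=C\[C@@H]1O[C@H](C[C@@H]1OC)[C@@H](C)C=C | intermediate
12 | (2S)-but-3-yn-2-ol | C#C[C@H](C)O | starting material
13 | bromoethene | C=CBr | starting material
14 | (2S)-hex-5-en-3-yn-2-ol | C=CC#C[C@H](C)O | intermediate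
15 | (2S,3E)-hexa-3,5-dien-2-ol | C=C/C=C/[C@H](C)O | intermediate
16 | (1S)-1-[(2S,3S)-3-ethenyloxiran-2-yl]ethan-1-ol | C=C[C@@H]1O[C@H]1[C@H](C)O | intermediate
17 | tert-butyl{(1S)-1-[(2R,3S)-3-ethenyloxiran-2-yl]ethoxy}dimethylsilane | C=C[C@@H]1O[C@H]1[C@H](C)O[Si](C)(C)C(C)(C)C | intermediate
18 | (2Z)-3-[(2S,3S,5R)-5-[(2S,3E)-4-[(2S,3R)-3-[(1S)-1-(tert-butyldimethylsilyloxy)ethyl]oxiran-2-yl]but-3-en-2-yl]-3-methoxyoxolan-2-yl]-2-methylprop-2-en-1-ol | OC/C(C)=C\[C@@H]1O[C@H](C[C@@H]1OC)[C@@H](C)/C=C/[C@@H]1O[C@H]1[C@H](C)O[Si](C)(C)C(C)(C)C | intermediate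
19 | (2Z)-3-[(2S,3S,5R)-5-[(2S,3E)-4-[(2S,3R)-3-[(1S)-1-(tert-butyldimethylsilyloxy)ethyl]oxiran-2-yl]but-3-en-2-yl]-3-methoxyoxolan-2-yl]-2-methylprop-2-enal | O=C/C(C)=C\[C@@H]1O[C@H](C[C@@H]1OC)[C@@H](C)/C=C/[C@@H]1O[C@H]1[C@H](C)O[Si](C)(C)C(C)(C)C | intermediate
20 | (4R,5Z)-6-[(2S,3S,5R)-5-[(2S,3E)-4-[(2S,3R)-3-[(1S)-1-(tert-butyldimethylsilyloxy)ethyl]oxiran-2-yl]but-3-en-2-yl]-3-methoxyoxolan-2-yl]-5-methylhex-5-en-1-yn-4-ol | C#CC[C@@H](O)/C(C)=C\[C@@H]1O[C@H](C[C@@H]1OC)[C@@H](C)/C=C/[C@@H]1O[C@H]1[C@H](C)O[Si](C)(C)C(C)(C)C | intermediate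
21 | prop-2-yn-1-ol | C#CCO | starting material
22 | [(1E)-3-(dimethylalumanyloxy)-2-methylprop-1-en-1-yl]dimethylalumane | C[Al](C)OC/C(C)=C/[Al](C)C | intermediate
23 | (2E)-3-iodo-2-methylprop-2-en-1-ol | OC/C(C)=C/I | intermediate
24 | (2E)-3-iodo-2-methylprop-2-enal | O=C/C(C)=C/I | intermediate
25 | O-[bis(isopinocampheyl)boryl] ether (borinate) of 26 | C=C[C@H](C)[C@H](OB([C@@H]1C[C@@H]2C[C@H]([C@H]1C)C2(C)C)[C@@H]1C[C@@H]2C[C@H]([C@H]1C)C2(C)C)/C(C)=C/I | intermediate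
26 | (1E,3S,4S)-1-iodo-2,4-dimethylhexa-1,5-dien-3-ol | C=C[C@H](C)[C@H](O)/C(C)=C/I | intermediate
27 | (1E,3S,4S)-1-iodo-2,4-dimethylhexa-1,5-dien-3-yl 2-methylprop-2-enoate | C=C[C@H](C)[C@H](OC(=O)C(C)=C)/C(C)=C/I | intermediate
28 | (5S,6S)-6-[(1E)-1-iodoprop-1-en-2-yl]-3,5-dimethyl-5,6-dihydro-2H-pyran-2-one | O=C1O[C@H](/C(C)=C/I)[C@@H](C)C=C1C | intermediate
29 | lithium (2Z,4S,5S,6E)-5-hydroxy-7-iodo-2,4,6-trimethylhepta-2,6-dienoate | [Li+].[O-]C(=O)/C(C)=C\[C@H](C)[C@H](O)/C(C)=C/I | intermediate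
30 | triethylsilyl (2Z,4S,5S,6E)-7-iodo-2,4,6-trimethyl-5-(triethylsilyloxy)hepta-2,6-dienoate | CC[Si](CC)(CC)OC(=O)/C(C)=C\[C@H](C)[C@H](O[Si](CC)(CC)CC)/C(C)=C/I | intermediate
31 | (2Z,4S,5S,6E)-7-iodo-2,4,6-trimethyl-5-(triethylsilyloxy)hepta-2,6-dienoic acid | OC(=O)/C(C)=C\[C@H](C)[C@H](O[Si](CC)(CC)CC)/C(C)=C/I | intermediate
32 | seco ester: 19-O-[(2Z,4S,5S,6E)-7-iodo-2,4,6-trimethyl-5-(triethylsilyloxy)hepta-2,6-dienoyl] derivative of the C8–C24 chain with C8≡C9 alkyne; 11R-OH; 12Z; 14,17-oxolane (14S; 15S-OMe; 17R); 18R-Me; 19R; 20E; 22R-OH; 23S-OTBS | O=C(O[C@H](/C=C/[C@@H](O)[C@H](C)O[Si](C)(C)C(C)(C)C)[C@H](C)[C@H]1C[C@H](OC)[C@@H](O1)/C=C(/C)[C@H](O)CC#C)/C(C)=C\[C@H](C)[C@H](O[Si](CC)(CC)CC)/C(C)=C/I | intermediate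
33 | bis-silylated seco ester: as 32 with 11-OTBS and 22-OTBS | O=C(O[C@H](/C=C/[C@@H](O[Si](C)(C)C(C)(C)C)[C@H](C)O[Si](C)(C)C(C)(C)C)[C@H](C)[C@H]1C[C@H](OC)[C@@H](O1)/C=C(/C)[C@H](O[Si](C)(C)C(C)(C)C)CC#C)/C(C)=C\[C@H](C)[C@H](O[Si](CC)(CC)CC)/C(C)=C/I | intermediate
34 | (5S)-5-deoxo-5-(triethylsilyloxy)-8,9-didehydro-11,22,23-tris-O-(tert-butyldimethylsilyl)maltepolide D (20-membered lactone with C8≡C9 alkyne; 2Z,6E,12Z,20E) | CO[C@H]1C[C@H]2O[C@H]1/C=C(/C)[C@H](O[Si](C)(C)C(C)(C)C)CC#C/C=C(\C)[C@@H](O[Si](CC)(CC)CC)[C@@H](C)/C=C(/C)C(=O)O[C@H](/C=C/[C@@H](O[Si](C)(C)C(C)(C)C)[C@H](C)O[Si](C)(C)C(C)(C)C)[C@@H]2C | intermediate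
35 | (5S)-5-deoxo-5-(triethylsilyloxy)-11,22,23-tris-O-(tert-butyldimethylsilyl)maltepolide D (2Z,6E,8Z,12Z,20E) | CO[C@H]1C[C@H]2O[C@H]1/C=C(/C)[C@H](O[Si](C)(C)C(C)(C)C)C/C=C\C=C(/C)[C@@H](O[Si](CC)(CC)CC)[C@@H](C)/C=C(/C)C(=O)O[C@H](/C=C/[C@@H](O[Si](C)(C)C(C)(C)C)[C@H](C)O[Si](C)(C)C(C)(C)C)[C@@H]2C | intermediate
36 | (5S)-5-deoxo-5-hydroxy-11,22,23-tris-O-(tert-butyldimethylsilyl)maltepolide D | CO[C@H]1C[C@H]2O[C@H]1/C=C(/C)[C@H](O[Si](C)(C)C(C)(C)C)C/C=C\C=C(/C)[C@@H](O)[C@@H](C)/C=C(/C)C(=O)O[C@H](/C=C/[C@@H](O[Si](C)(C)C(C)(C)C)[C@H](C)O[Si](C)(C)C(C)(C)C)[C@@H]2C | intermediate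
37 | 11,22,23-tris-O-(tert-butyldimethylsilyl)maltepolide D | CO[C@H]1C[C@H]2O[C@H]1/C=C(/C)[C@H](O[Si](C)(C)C(C)(C)C)C/C=C\C=C(/C)C(=O)[C@@H](C)/C=C(/C)C(=O)O[C@H](/C=C/[C@@H](O[Si](C)(C)C(C)(C)C)[C@H](C)O[Si](C)(C)C(C)(C)C)[C@@H]2C | intermediate
38 | maltepolide D | CO[C@H]1C[C@H]2O[C@H]1/C=C(/C)[C@H](O)C/C=C\C=C(/C)C(=O)[C@@H](C)/C=C(/C)C(=O)O[C@H](/C=C/[C@@H](O)[C@H](C)O)[C@@H]2C | target

**Step count and risks**

Total: 28 steps. Longest linear sequence: 18 steps (steps 1–8, 13–15 and 22–28, from hexa-1,5-dien-3-ol).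

Most likely to fail:

Step 22 (proposed new coupling). The risks are attack at C21 instead of C19, loss of 1,4-chirality transfer, and insertion of the catalyst into the C–I bond. The fallback uses known chemistry, sets out from 20 and comes back at 33. Compound 20 is treated with Pd(PPh3)4 and acetic acid in THF at 0 °C (known 1,4-addition of acetic acid to a vinyl epoxide, no iodide present) to give the 19R-acetate with free 22-OH, hydroxy acetate F1. Both free hydroxyls are silylated (TBSOTf, 2,6-lutidine) to give bis-silyl acetate F2. The acetate is removed (K2CO3, MeOH) to give C19 alcohol F3. Acid 31 is activated with 2,4,6-trichlorobenzoyl chloride and Et3N as mixed anhydride F4, which acylates F3 (DMAP, toluene, 0 °C; Yamaguchi esterification, kept cold and short to limit 2Z to 2E isomerisation) to give 33.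

Step 13 (cross-metathesis with the vinyl epoxide). The risks are low conversion between two hindered alkenes and a poor E/Z ratio. The fallback sets out from 10 and comes back at 18. Enoate 10 undergoes cross-metathesis with crotonaldehyde (second-generation Hoveyda–Grubbs catalyst, CH2Cl2, 40 °C) to give enal F5. Wittig reaction with 1-(triphenylphosphoranylidene)propan-2-one gives dienone F6. Reduction with (R)-Me-CBS and BH3·SMe2 gives (S)-dienol F7. Sharpless epoxidation (Ti(OiPr)4, L-(+)-DIPT, t-BuOOH) gives epoxy alcohol F8. Silylation (TBSCl, imidazole) gives silyl ether F9, and iBu2AlH at −78 °C reduces the ester to 18.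

Step 24 (ring-closing Sonogashira). The risks are oligomerisation and a strained cyclic enyne. The fallback sets out from 33 and comes back at 35, so step 25 is not needed. Z-selective trans-hydroboration of the terminal alkyne of 33 ([Rh(cod)Cl]2, P(iPr)3, Et3N, pinacolborane, cyclohexane, rt) gives (Z)-alkenylboronate F10. Intramolecular Suzuki–Miyaura coupling (Pd(PPh3)4, TlOEt, THF/H2O, 1 mM, rt) then closes the ring directly to the 6E,8Z-diene 35.

**Further compounds**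

F1 | step 22 | (19R)-19-O-acetyl C8–C24 fragment with free 11-OH and 22-OH; 23-OTBS; C8≡C9 alkyne | CC(=O)O[C@H](/C=C/[C@@H](O)[C@H](C)O[Si](C)(C)C(C)(C)C)[C@H](C)[C@H]1C[C@H](OC)[C@@H](O1)/C=C(/C)[C@H](O)CC#C
F2 | step 22 | (19R)-19-O-acetyl-11,22,23-tris-O-TBS C8–C24 fragment | CC(=O)O[C@H](/C=C/[C@@H](O[Si](C)(C)C(C)(C)C)[C@H](C)O[Si](C)(C)C(C)(C)C)[C@H](C)[C@H]1C[C@H](OC)[C@@H](O1)/C=C(/C)[C@H](O[Si](C)(C)C(C)(C)C)CC#C
F3 | step 22 | (19R)-19-hydroxy-11,22,23-tris-O-TBS C8–C24 fragment | O[C@H](/C=C/[C@@H](O[Si](C)(C)C(C)(C)C)[C@H](C)O[Si](C)(C)C(C)(C)C)[C@H](C)[C@H]1C[C@H](OC)[C@@H](O1)/C=C(/C)[C@H](O[Si](C)(C)C(C)(C)C)CC#C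
F4 | step 22 | 2,4,6-trichlorobenzoic (2Z,4S,5S,6E)-7-iodo-2,4,6-trimethyl-5-(triethylsilyloxy)hepta-2,6-dienoic anhydride | O=C(OC(=O)/C(C)=C\[C@H](C)[C@H](O[Si](CC)(CC)CC)/C(C)=C/I)c1c(Cl)cc(Cl)cc1Cl
F5 | step 13 | ethyl (2Z)-3-[(2S,3S,5R)-3-methoxy-5-[(2S,3E)-5-oxopent-3-en-2-yl]oxolan-2-yl]-2-methylprop-2-enoate | CCOC(=O)/C(C)=C\[C@@H]1O[C@H](C[C@@H]1OC)[C@@H](C)/C=C/C=O
F6 | step 13 | ethyl (2Z)-3-[(2S,3S,5R)-3-methoxy-5-[(2S,3E,5E)-7-oxoocta-3,5-dien-2-yl]oxolan-2-yl]-2-methylprop-2-enoate | CCOC(=O)/C(C)=C\[C@@H]1O[C@H](C[C@@H]1OC)[C@@H](C)/C=C/C=C/C(C)=O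
F7 | step 13 | ethyl (2Z)-3-[(2S,3S,5R)-5-[(2S,3E,5E,7S)-7-hydroxyocta-3,5-dien-2-yl]-3-methoxyoxolan-2-yl]-2-methylprop-2-enoate | CCOC(=O)/C(C)=C\[C@@H]1O[C@H](C[C@@H]1OC)[C@@H](C)/C=C/C=C/[C@H](C)O
F8 | step 13 | ethyl (2Z)-3-[(2S,3S,5R)-5-[(2S,3E)-4-[(2S,3S)-3-[(1S)-1-hydroxyethyl]oxiran-2-yl]but-3-en-2-yl]-3-methoxyoxolan-2-yl]-2-methylprop-2-enoate | CCOC(=O)/C(C)=C\[C@@H]1O[C@H](C[C@@H]1OC)[C@@H](C)/C=C/[C@@H]1O[C@H]1[C@H](C)O
F9 | step 13 | ethyl (2Z)-3-[(2S,3S,5R)-5-[(2S,3E)-4-[(2S,3R)-3-[(1S)-1-(tert-butyldimethylsilyloxy)ethyl]oxiran-2-yl]but-3-en-2-yl]-3-methoxyoxolan-2-yl]-2-methylprop-2-enoate | CCOC(=O)/C(C)=C\[C@@H]1O[C@H](C[C@@H]1OC)[C@@H](C)/C=C/[C@@H]1O[C@H]1[C@H](C)O[Si](C)(C)C(C)(C)C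
F10 | step 24 | seco ester 33 with the terminal alkyne replaced by a (8Z)-alkenyl pinacolboronate | O=C(O[C@H](/C=C/[C@@H](O[Si](C)(C)C(C)(C)C)[C@H](C)O[Si](C)(C)C(C)(C)C)[C@H](C)[C@H]1C[C@H](OC)[C@@H](O1)/C=C(/C)[C@H](O[Si](C)(C)C(C)(C)C)C/C=C\B1OC(C)(C)C(C)(C)O1)/C(C)=C\[C@H](C)[C@H](O[Si](CC)(CC)CC)/C(C)=C/I
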